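At early times the spring run, the very flask we are asked about, loses starting material faster than it gains target: 17 percentage points against 13.6% over the first 5.00 h.

the same everywhere: starting material 29 mM; free catalyst 5 mol%
- spring: second substrate 1 equiv; coupling partner 0.50 equiv; temperature 50 °C; the very flask that is asked about, followed so far
- autumn: second substrate 1 equiv; coupling partner 0.50 equiv; temperature 45 °C; run made earlier
- flask: second substrate 1.00 equiv; coupling partner 0.500 equiv; temperature 50 °C; time 2.5 d

- spring (time / h: target / %, starting material / %): 5.00: 13.6, 83.1; 8.00: 19.1, 76.0; 12.0: 21.8, 69.6; 15.0: 25.0, 65.9; 25.0: 29.0, 60.1; 40.0: 28.8, 58.3; 60.0: 27.3, 58.1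
- autumn (time / h: target / %, starting material / %): 5.00: 9.7, 87.3; 8.00: 13.5, 81.1; 12.0: 18.0, 76.1; 15.0: 21.2, 73.1; 25.0: 25.2, 64.4; 40.0: 26.6, 62.4; 60.0: 26.7, 60.1

(scatter of a reading: 0.5 percentage points)

- elm: change nothing and wait 5.0 d more
- ash: at 2.5 d add free catalyst, 50.0% of the amount charged, then wait 5.0 d
- birch: at 2.5 d take out 90% of the target then present, then wait 5.0 d
- cedar: at 2.5 d raise the temperature by 25 K, then wait 5.0 d
- larch: at 2.5 d add coupling partner, 50.0% of the amount charged, then wait 5.0 d

- what is taken out of target is counted as made
- what was read earlier has a scatter of 0.5 percentage points, one standard deviation
- additions bring no volume worth counting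

1. target, in percent of the starting material first charged, at 2.5 d
2. the option that brings most further target ("none" if no option brings more than 2 percentage points) (elm / ash / birch / cedar / larch / none)
3. target present, with what was taken out counted in, in percent of the starting material first charged, after birch
4. target present, with what was taken out counted in, in percent of the starting material first charged, after cedar

We follow how that comparison drifts. Starting material stops near 58.1% in the spring run and near 60.1% in the cooler autumn run, so we read the stop as a charge used up rather than a slow clock, and we take coupling partner, charged at 0.500 equiv, as the limiting reagent. Each point of partner then spent 0.838 of a point of starting material in the spring run. Since the flask at 2.5 d is the spring run's last reading, we commit to about 27.3% for now. Larch adds 25.0% of partner, reckoned on the starting material charged, so it should spend about 20.9% more starting material.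

The weak link is that first ratio. Catalyst charged at 5 mol% can hold starting material that no partner has touched, and the early gap points the same way. Taking that amount off gives the partner yield, the points of starting material carried through to product per point of partner charged: 0.738. By this reckoning larch turns about 18.4%. At 25.0 h in the spring run, target read 0.831 of what had been turned, which makes about 15.3% new target. The spring run's late slide, carried over 5.0 d, takes off 5.8 points, so we expect larch to gain about 9.5 points.

The forecast gives 27.5% for now, names larch, and puts birch at 26.5% and cedar at 4%, between 0.5% and 13%, saying of cedar: “this is the least certain figure”.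

The flask gives 27.7%, larch best at 6.3 points, birch 29.1%, and cedar 19.1%, higher than the top of the forecast's range.

    second substrate + free catalyst ⇌ catalyst intermediate B (K = 45.0 /M, k = 1.35 /M/min, Ea = 58.0 kJ/mol, ΔH = −60.0 kJ/mol)
    coupling partner + catalyst intermediate A → free catalyst + target (k = 1.71 /M/min, Ea = 44.0 kJ/mol)
    starting material + free catalyst ⇌ catalyst intermediate A (K = 3340 /M, k = 1.53 /M/min, Ea = 72.0 kJ/mol, ΔH = 14.0 kJ/mol)
    coupling partner + catalyst intermediate B → free catalyst + second product (k = 2.26 /M/min, Ea = 70.0 kJ/mol)
    target + free catalyst ⇌ isomer of the product + free catalyst, rate k5*[free catalyst]*[target] forward; the back reaction follows from the equilibrium constant (K = 0.935, k = 1.49 /M/min, Ea = 53.0 kJ/mol, ΔH = 12.0 kJ/mol)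
    (constants at 50 °C)

By its forward step alone, with the other concentrations as charged, target has a half-life of 5.3 h, short against 2.5 d, but free catalyst in this flask stands at 1.73% of its charge at 60.0 h. Left alone, this flask still holds 19.8% of target beside 17.1% of isomer of the product after 600 h. Target plus isomer per point of partner comes to 0.739 in this flask at 60.0 h, against our 0.738. In the neighbour charged with 1.20 equiv of partner it comes to 0.637.

Readings and results come from a simulation for substances that don't exist.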